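Two questions stood on the west flask, followed on to 20 h.

| setting | west | north-west | flask |
|---|---|---|---|
| substrate | 20 mM | 10 mM | 20 mM |
| coupling partner | 12 mM | 12 mM | 12.0 mM |
| protic impurity | 6 mM | 6 mM | 6.00 mM |
| precatalyst | 0.20 mM | 0.20 mM | 0.20 mM |
| remark | the very flask that is asked about, followed so far | run made earlier |  |
| time |  |  | 20 h |

| run | time / h | catalyst intermediate B / % | product / % | catalyst intermediate C / % | substrate / % |
|---|---|---|---|---|---|
| west | 1.50 | 0.3 | 0 | 0 | 99.8 |
| west | 3.00 | 0.3 | 0.3 | 0 | 99.4 |
| west | 5.00 | 0.5 | 1.0 | 0.3 | 98.9 |
| west | 6.00 | 0 | 1.8 | 0 | 98.7 |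
| north-west | 0.667 | 0 | 0.5 | 0.3 | 100.3 |
| north-west | 1.33 | 0 | 0.1 | 0 | 99.8 |
| north-west | 3.00 | 0 | 0.4 | 0 | 98.8 |
| north-west | 8.00 | 0 | 3.6 | 0 | 95.5 |

(readings scatter by 0.3 percentage points)



- the species in which most of what was charged as substrate, at 20 h sits (catalyst intermediate B / product / catalyst intermediate C / substrate)
- the largest share itself, whichever of these holds it, in percent of the substrate charged

I began with the end state. The coupling partner was the limiting reagent: one of each would allow 60.0 % of the substrate charge to react, and 30.0 % if each protic impurity took one coupling partner away. Then I asked how fast that end was approached. The loss was speeding up, so I let it grow with the square of time. Scaled by the square of the time, the west product reading, 1.8 % at 6.00 h, gave 20.0 % lost by the asked time.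

That reading was the weak link, since the west substrate showed a loss of 1.30 %, less than the product, with a scatter of 0.3 percentage points on each. So I reforged it from the larger loss in the north-west run, 4.50 % of a charge half as large. Taking the amount lost as the same in both runs and counting it as a fraction of the west charge, I kept the ramp time, a scale such that the fraction lost is the square of the time over the ramp time: 53.3 h. The west substrate reading gave 52.6 h, so the two runs agreed. By 20 h the ramp time meant 14.1 % lost, below the lower ceiling, and I committed to 85.9 % substrate.

The forecast said substrate at 80 %, within 62 % to 92 %, lower than my figure, on the ground that “Product formation accelerates, which indicates an induction period”.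

The west flask gave substrate at 87.6 %, with product at 12.2 %. Its own ramp time came to 56.7 h, longer than my 53.3 h.

    coupling partner + free catalyst ⇌ catalyst intermediate A (K = 80.3 M⁻¹, k = 33.0 M⁻¹ min⁻¹)
    substrate + catalyst intermediate A → catalyst intermediate B (k = 24.9 M⁻¹ min⁻¹)
    catalyst intermediate B ⇌ catalyst intermediate C (K = 8.80, k = 22.9 min⁻¹)
    catalyst intermediate C ⇌ free catalyst + product (K = 0.0254 M, k = 0.0931 min⁻¹)
    coupling partner + protic impurity → quenched reagent (k = 0.205 M⁻¹ min⁻¹)
    precatalyst → free catalyst (k = 4.93 × 10⁻⁴ min⁻¹)

The scheme shows precatalyst feeding free catalyst, so for the neighbouring flask with 0.34 mM of precatalyst, all else as in the west flask, I took the fraction lost in proportion to the precatalyst charge, which shortened my ramp time to 40.9 h. This predicted 76.1 % substrate left at 20 h. That neighbouring flask holds 80.7 % substrate at 20.0 h.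

(Readings and results are calculated on assumed constants, noise included.)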